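**Retrosynthetic overview**
1. Feature: rings B and D are the same pentasubstituted ring, one on each outer oxygen of ring C. Going round ring B, the sequence is B4 (O to ring C), B5 (OH), B6 (C-bound ring G), B1 (O to ring A), B2 (H), B3 (OH), which is the pattern a cyclobutenone/heteroatom-alkyne benzannulation writes onto a new phenol.
2. Last operation: all nineteen hydroxyls are revealed at once from fifteen methyl ethers, two ethyl ethers and two phenols that are already free.
3. Key disconnection: cutting B5-B6 and B1-B2 (D6-D5 and D4-D3) takes rings B and D back to a ring C bis(4-aryloxy-3-ethoxycyclobutenone) and two molecules of an aryl aryloxy alkyne that carries rings G and A (F and E).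
4. The bis(cyclobutenone) comes from a ring C bis(aryloxyacetic acid) by ketene/ethoxyacetylene [2+2] addition. Its ring C-O-CH2 bonds are Williamson bonds, and its ring C-O-ring H bond is an Ullmann bond between a 2,6-disubstituted phenol and an unhindered iodide. The alkyne comes from trichloroethylene, a phenol and an aryl iodide (Negishi).
5. Ring order: rings A, C, E, F, G and H are bought as arenes. Two cyclobutenone rings are made in step 7 and consumed in step 10, where rings B and D close together as the last rings.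

Key step: step 10

Remark: the target has no stereogenic unit, because each biaryl axis bears a symmetric 2,4,6-trihydroxyphenyl ring; in the twofold steps the transient species are drawn with both arms at the same stage, although the arms react independently.

**Step 1**
Reactants: 1 2-chloro-1,3-dimethoxybenzene
Product: 3 2-chloro-5-iodo-1,3-dimethoxybenzene, via aryl pinacol boronate 2 (not isolated)
Conditions: [Ir(OMe)(cod)]2 (1.5 mol %), dtbpy (3 mol %), B2pin2 (1.0 equiv), THF, 80 °C; evaporate; then CuI (10 mol %), 1,10-phenanthroline (20 mol %), KI, MeOH/H2O, air, 80 °C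
Reagents that add atoms: potassium iodide [K+].[I-]; bis(pinacolato)diboron CC1(C)OB(OC1(C)C)B1OC(C)(C)C(C)(C)O1 (its boryl group stands only in 2)
Why: Iridium-catalysed C-H borylation is governed by sterics and can reach only C5 of this 1,2,3-trisubstituted arene, and the copper-catalysed aerobic iododeboronation of the crude boronate then exchanges boron for iodine at that carbon without electrophilic halogenation of the activated ring.

**Step 2**
Reactants: 4 5-methoxyresorcinol
Product: 5 1-methoxy-3,5-bis(methoxymethoxy)benzene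
Conditions: MOMCl (2.5 equiv), i-Pr2NEt, CH2Cl2, 0 °C to rt
Reagents that add atoms: chloromethyl methyl ether COCCl
Why: Standard O-alkylation of both phenols installs two base-stable acetal ethers that also serve as the directing groups of step 3.

**Step 3**
Reactants: 5 1-methoxy-3,5-bis(methoxymethoxy)benzene
Product: 8 4-methoxy-2,6-bis(methoxymethoxy)phenol, via aryllithium 6 (not isolated), via dimethyl arylboronate 7 (not isolated)
Conditions: n-BuLi, THF, 0 °C to rt; B(OMe)3, -78 °C to rt; then 30 % H2O2, aq NaOH, 0 °C; NH4Cl work-up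
Reagents that add atoms: hydrogen peroxide OO; for the intermediates only: n-butyllithium [Li]CCCC (lithium of 6), trimethyl borate COB(OC)OC (boron and methoxy groups of 7)
Why: Directed ortho-metalation should take place at the carbon between the two chelating methoxymethoxy groups, which outrank methoxy as directing groups, and borylation followed by boronate oxidation (1,2-aryl shift to oxygen) turns the C-Li bond into the phenol at the same position.

**Step 4**
Reactants: 8 4-methoxy-2,6-bis(methoxymethoxy)phenol; 3 2-chloro-5-iodo-1,3-dimethoxybenzene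
Product: 9 2-(4-chloro-3,5-dimethoxyphenoxy)-5-methoxy-1,3-bis(methoxymethoxy)benzene
Conditions: CuI (10 mol %), picolinic acid (20 mol %), K3PO4, DMSO (degassed), 90 °C, argon
Reagents that add atoms: none
Why: The Ullmann diaryl ether synthesis with CuI and picolinic acid tolerates 2,6-disubstituted phenols, iodide 3 has two free ortho positions, and its doubly flanked C-Cl bond does not react under copper catalysis.

**Step 5**
Reactants: 9 2-(4-chloro-3,5-dimethoxyphenoxy)-5-methoxy-1,3-bis(methoxymethoxy)benzene
Product: 10 2-(4-chloro-3,5-dimethoxyphenoxy)-5-methoxybenzene-1,3-diol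
Conditions: HCl (cat.), MeOH, 50 °C
Reagents that add atoms: none
Why: Acid-catalysed transacetalisation in methanol removes both methoxymethyl groups, while the methyl aryl ethers, the diaryl ether and the aryl chloride are inert.

**Step 6**
Reactants: 10 2-(4-chloro-3,5-dimethoxyphenoxy)-5-methoxybenzene-1,3-diol; 11 methyl bromoacetate (2.4 equiv)
Product: 13 2,2'-{[2-(4-chloro-3,5-dimethoxyphenoxy)-5-methoxy-1,3-phenylene]bis(oxy)}diacetic acid, via dimethyl diester 12 (not isolated)
Conditions: K2CO3, DMF, rt to 50 °C; then LiOH, THF/H2O, rt; then 1 M HCl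
Reagents that add atoms: lithium hydroxide [Li+].[OH-]
Why: A twofold Williamson ether synthesis at a primary alpha-bromo ester builds the later ring C-O-B4 and ring C-O-D1 bonds as unhindered O-CH2 bonds, and saponification in the same flask gives a diacid that can be purified by acid-base extraction.

**Step 7**
Reactants: 13 the diacid of step 6; 14 ethoxyacetylene (6 equiv)
Product: 17 4,4'-{[2-(4-chloro-3,5-dimethoxyphenoxy)-5-methoxy-1,3-phenylene]bis(oxy)}bis(3-ethoxycyclobut-2-en-1-one) (meso/dl mixture), via bis(acid chloride) 15 (not isolated), via bis(aryloxyketene) 16 (not isolated)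
Conditions: Me2C=C(Cl)NMe2 (2.1 equiv), CH2Cl2, 0 °C; then 14, Et3N (2.4 equiv, slow addition), 0 °C to rt; chromatography on Et3N-deactivated silica
Reagents that add atoms: 1-chloro-N,N,2-trimethylprop-1-en-1-amine CC(C)=C(Cl)N(C)C (chlorine of 15 only)
Why: The alpha-chloroenamine forms the acid chloride without HCl (so no Friedel-Crafts closure onto activated ring C), slow dehydrochlorination keeps the aryloxyketene dilute, and the known ketene/alkoxyalkyne [2+2] cycloaddition joins the ketene carbonyl carbon to the unsubstituted nucleophilic alkyne carbon, which places ethoxy at C3 and aryloxy at C4, the two C4 stereocentres forming without control and being erased in step 10.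

**Step 8**
Reactants: 18 2,4,6-trimethoxyphenol; 19 trichloroethylene
Product: 21 2-{[(E)-1,2-dichloroethenyl]oxy}-1,3,5-trimethoxybenzene, via dichloroacetylene 20 (not isolated)
Conditions: K2CO3, DMF, 70 °C, argon
Reagents that add atoms: none
Why: Base-induced loss of HCl from trichloroethylene gives dichloroacetylene in situ, and anti addition of the phenoxide to it is the established route to (E)-1,2-dichlorovinyl aryl ethers.

**Step 9**
Reactants: 21 2-{[(E)-1,2-dichloroethenyl]oxy}-1,3,5-trimethoxybenzene; 22 2-iodo-1,3,5-trimethoxybenzene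
Product: 26 1,3,5-trimethoxy-2-{[(2,4,6-trimethoxyphenyl)ethynyl]oxy}benzene, via chloroethynyl ether 23 (not isolated), via lithium aryloxyacetylide 24 (not isolated), via aryloxyethynylzinc chloride 25 (not isolated)
Conditions: n-BuLi (2.2 equiv), THF, -78 to -40 °C; ZnCl2, -78 to 0 °C; then 22, Pd(PPh3)4 (5 mol %), THF, rt to 50 °C; neutral work-up, basic alumina
Reagents that add atoms: for the intermediates only: n-butyllithium [Li]CCCC (lithium of 24), zinc dichloride Cl[Zn]Cl (zinc and chlorine of 25)
Why: Elimination of HCl and chlorine-lithium exchange give the lithium aryloxyacetylide, and after transmetalation to zinc a Negishi alkynylation of iodide 22 forms the later B6-ring G bond as an sp-sp2 bond, where the linear alkyne meets little hindrance from the two ortho methoxy groups.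

**Step 10**
Reactants: 17 ring C bis(4-aryloxy-3-ethoxycyclobutenone) (diastereomer mixture); 26 aryl aryloxy alkyne (3 equiv)
Product: 31 eight-ring ether with free B5 and D6 hydroxyls, via bis(vinylketene) 27 (not isolated), via bis(4-vinylcyclobutenone) 28 (not isolated), via bis(dienylketene) 29 (not isolated), via bis(cyclohexadienone) 30 (not isolated)
Conditions: toluene (degassed, 0.3 M), sealed tube, 110 °C, then 150 °C
Reagents that add atoms: none
Why: Proposed new method: Each cyclobutenone should open in a conrotatory four-electron electrocyclic reaction, the C4 aryloxy donor turning outward, to vinylketene 27, whose ketene C=C bond adds [2+2] to alkyne 26 to give 4-vinylcyclobutenone 28; 28 reopens reversibly, and the dienylketene 29 that has the vinyl group turned inward is drained by ring closure to cyclohexadienone 30 and tautomerisation to phenol 31. The closest known reaction type is the Danheiser benzannulation of cyclobutenones with alkoxy- and siloxyalkynes; untested are the aryl aryloxy alkyne, the 3-alkoxy-4-aryloxy cyclobutenone and the twofold run on one core. Rings B and D each close by a thermal disrotatory six-electron electrocyclisation that joins the ketene carbon (B5, D6) to the enol ether terminus (B4, D1), after the [2+2] step has made B5-B6 and B1-B2 (D6-D5 and D4-D3). No stereocentre remains: the C4 centres of 17 and the sp3 carbons of 28 and 30 vanish on aromatisation, so both diastereomers of 17 converge, and each biaryl axis bears a symmetric ring. The selectivity needed is the orientation of the [2+2] addition, and it is secured by the ether oxygen on the sp carbon, which makes the aryl-bearing carbon the nucleophile that attacks the ketene carbonyl carbon (the same bias that sends a proton to the benzylic carbon of beta-alkoxystyrenes), by the two ortho methoxy groups of ring A, which twist that ring out of conjugation and leave the oxygen lone pair to the triple bond, and by sterics, since the bulky aryl-bearing carbon meets the unsubstituted ketene carbon. Alkyne 26 has no beta hydrogen for a retro-ene loss and should stand the temperature, and its excess should hold down ketene self-addition and acylation of the new, hindered phenols.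

**Step 11**
Reactants: 31 eight-ring ether with free B5 and D6 hydroxyls
Product: 32 CNP0275555.0 (target)
Conditions: BBr3 (about 2.5 equiv per ether), CH2Cl2, -78 °C to rt, argon; then H2O, 0 °C; Sephadex LH-20, degassed solvents
Reagents that add atoms: none
Why: In this Lewis acid-mediated ether cleavage bromide attacks the alkyl carbon of each boron-complexed alkyl aryl ether, so all fifteen methyl and both ethyl ethers should fall while the diaryl ether, biaryl and C-Cl bonds, which offer no sp3 carbon, stay intact.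

**Compound list**
1 | 2-chloro-1,3-dimethoxybenzene | COc1cccc(OC)c1Cl | starting material
2 | 2-(4-chloro-3,5-dimethoxyphenyl)-4,4,5,5-tetramethyl-1,3,2-dioxaborolane | COc1cc(B2OC(C)(C)C(C)(C)O2)cc(OC)c1Cl | intermediate
3 | 2-chloro-5-iodo-1,3-dimethoxybenzene | COc1cc(I)cc(OC)c1Cl | intermediate
4 | 5-methoxyresorcinol | COc1cc(O)cc(O)c1 | starting material
5 | 1-methoxy-3,5-bis(methoxymethoxy)benzene | COCOc1cc(OC)cc(OCOC)c1 | intermediate
6 | [4-methoxy-2,6-bis(methoxymethoxy)phenyl]lithium | [Li]c1c(OCOC)cc(OC)cc1OCOC | intermediate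
7 | dimethyl [4-methoxy-2,6-bis(methoxymethoxy)phenyl]boronate | COCOc1cc(OC)cc(OCOC)c1B(OC)OC | intermediate
8 | 4-methoxy-2,6-bis(methoxymethoxy)phenol | COCOc1cc(OC)cc(OCOC)c1O | intermediate
9 | 2-(4-chloro-3,5-dimethoxyphenoxy)-5-methoxy-1,3-bis(methoxymethoxy)benzene | COCOc1cc(OC)cc(OCOC)c1Oc1cc(OC)c(Cl)c(OC)c1 | intermediate
10 | 2-(4-chloro-3,5-dimethoxyphenoxy)-5-methoxybenzene-1,3-diol | COc1cc(O)c(Oc2cc(OC)c(Cl)c(OC)c2)c(O)c1 | intermediate
11 | methyl bromoacetate | COC(=O)CBr | starting material
12 | dimethyl 2,2'-{[2-(4-chloro-3,5-dimethoxyphenoxy)-5-methoxy-1,3-phenylene]bis(oxy)}diacetate | COC(=O)COc1cc(OC)cc(OCC(=O)OC)c1Oc1cc(OC)c(Cl)c(OC)c1 | intermediate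
13 | 2,2'-{[2-(4-chloro-3,5-dimethoxyphenoxy)-5-methoxy-1,3-phenylene]bis(oxy)}diacetic acid | OC(=O)COc1cc(OC)cc(OCC(O)=O)c1Oc1cc(OC)c(Cl)c(OC)c1 | intermediate
14 | ethoxyacetylene | CCOC#C | starting material
15 | 2,2'-{[2-(4-chloro-3,5-dimethoxyphenoxy)-5-methoxy-1,3-phenylene]bis(oxy)}diacetyl dichloride | ClC(=O)COc1cc(OC)cc(OCC(Cl)=O)c1Oc1cc(OC)c(Cl)c(OC)c1 | intermediate
16 | bis(aryloxyketene) of the ring C-ring H core | O=C=COc1cc(OC)cc(OC=C=O)c1Oc1cc(OC)c(Cl)c(OC)c1 | intermediate
17 | 4,4'-{[2-(4-chloro-3,5-dimethoxyphenoxy)-5-methoxy-1,3-phenylene]bis(oxy)}bis(3-ethoxycyclobut-2-en-1-one), meso/dl mixture | COc1cc(OC2C(=O)C=C2OCC)c(Oc2cc(OC)c(Cl)c(OC)c2)c(OC2C(=O)C=C2OCC)c1 | intermediate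
18 | 2,4,6-trimethoxyphenol | COc1cc(OC)c(O)c(OC)c1 | starting material
19 | trichloroethylene | ClC=C(Cl)Cl | starting material
20 | dichloroacetylene | ClC#CCl | intermediate
21 | 2-{[(E)-1,2-dichloroethenyl]oxy}-1,3,5-trimethoxybenzene | COc1cc(OC)c(O/C(Cl)=C\Cl)c(OC)c1 | intermediate
22 | 2-iodo-1,3,5-trimethoxybenzene | COc1cc(OC)c(I)c(OC)c1 | starting material
23 | 2-[(chloroethynyl)oxy]-1,3,5-trimethoxybenzene | COc1cc(OC)c(OC#CCl)c(OC)c1 | intermediate
24 | lithium (2,4,6-trimethoxyphenoxy)acetylide | [Li]C#COc1c(OC)cc(OC)cc1OC | intermediate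
25 | [(2,4,6-trimethoxyphenoxy)ethynyl]zinc chloride | Cl[Zn]C#COc1c(OC)cc(OC)cc1OC | intermediate
26 | 1,3,5-trimethoxy-2-{[(2,4,6-trimethoxyphenyl)ethynyl]oxy}benzene | COc1cc(OC)c(C#COc2c(OC)cc(OC)cc2OC)c(OC)c1 | intermediate
27 | bis(vinylketene): both arms ArO-CH=C(OEt)-CH=C=O, aryloxy trans to the ketene carbon chain | COc1cc(O/C=C(OCC)/C=C=O)c(Oc2cc(OC)c(Cl)c(OC)c2)c(O/C=C(OCC)/C=C=O)c1 | intermediate
28 | bis(4-vinylcyclobutenone): both arms 2-(2,4,6-trimethoxyphenyl)-3-(2,4,6-trimethoxyphenoxy)-4-[2-aryloxy-1-ethoxyvinyl]cyclobut-2-enone | COc1cc(O/C=C(OCC)/C2C(=O)C(c3c(OC)cc(OC)cc3OC)=C2Oc2c(OC)cc(OC)cc2OC)c(Oc2cc(OC)c(Cl)c(OC)c2)c(O/C=C(OCC)/C2C(=O)C(c3c(OC)cc(OC)cc3OC)=C2Oc2c(OC)cc(OC)cc2OC)c1 | intermediate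
29 | bis(dienylketene), central double bond with the two carbon chains cis | COc1cc(O/C=C(OCC)/C=C(\C(c2c(OC)cc(OC)cc2OC)=C=O)Oc2c(OC)cc(OC)cc2OC)c(Oc2cc(OC)c(Cl)c(OC)c2)c(O/C=C(OCC)/C=C(\C(c2c(OC)cc(OC)cc2OC)=C=O)Oc2c(OC)cc(OC)cc2OC)c1 | intermediate
30 | bis(cyclohexa-2,4-dienone), keto tautomer of 31 | COc1cc(OC2C(=O)C(c3c(OC)cc(OC)cc3OC)=C(Oc3c(OC)cc(OC)cc3OC)C=C2OCC)c(Oc2cc(OC)c(Cl)c(OC)c2)c(OC2C(=O)C(c3c(OC)cc(OC)cc3OC)=C(Oc3c(OC)cc(OC)cc3OC)C=C2OCC)c1 | intermediate
31 | eight-ring ether: rings A, E, F, G as trimethyl ethers, ring H as dimethyl ether, ring C as methyl ether, B3 and D2 as ethyl ethers, B5 and D6 as free phenols | COc1cc(Oc2c(OCC)cc(Oc3c(OC)cc(OC)cc3OC)c(-c3c(OC)cc(OC)cc3OC)c2O)c(Oc2cc(OC)c(Cl)c(OC)c2)c(Oc2c(OCC)cc(Oc3c(OC)cc(OC)cc3OC)c(-c3c(OC)cc(OC)cc3OC)c2O)c1 | intermediate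
32 | CNP0275555.0 | Oc1cc(O)c(Oc2cc(O)c(Oc3cc(O)cc(Oc4c(O)cc(Oc5c(O)cc(O)cc5O)c(-c5c(O)cc(O)cc5O)c4O)c3Oc3cc(O)c(Cl)c(O)c3)c(O)c2-c2c(O)cc(O)cc2O)c(O)c1 | target

**Step count**
Total steps: 11.
Longest linear sequence: 8 steps (4 to 5 to 8 to 9 to 10 to 13 to 17 to 31 to 32; steps 2, 3, 4, 5, 6, 7, 10, 11).

**Steps most likely to fail**

1. **Step 10 (new method).**
   - What may go wrong: capture of the vinylketene by the hindered triple bond, which has a donor on each side, may be slow. Ketene self-addition, acylation of freshly formed phenols by remaining ketene, and partial reversal of the addition orientation would then compete. Every inefficiency counts twice, because both arms must react.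
   - Fallback (known reaction types only, sets out from 17, comes back at 32): ring A and ring E are attached after the benzannulation instead of riding on the alkyne.
   - Commercial 2-ethynyl-1,3,5-trimethoxybenzene is lithiated, oxidised to the ynolate with lithium tert-butyl peroxide and O-silylated with TIPSOTf. This gives triisopropyl{[(2,4,6-trimethoxyphenyl)ethynyl]oxy}silane F1, a member of the alkyne class for which the Danheiser benzannulation is best established.
   - Heating 17 with F1 should give the bis(resorcinol monosilyl ether) F2.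
   - MeI/K2CO3 caps the two free phenols to give the bis(methyl ether) F3.
   - TBAF frees the B1 and D4 hydroxyls to give the bisphenol F4.
   - A twofold Ullmann etherification with iodide 22 (CuI, picolinic acid, K3PO4, DMSO) gives the fully alkylated eight-ring ether F5.
   - F5 is dealkylated with BBr3 as in step 11 to reach 32.

2. **Step 7.**
   - What may go wrong: the aryloxyketene may condense with itself faster than ethoxyacetylene captures it, the acid chloride may acylate ring C, and the vinylogous ester may hydrolyse during purification. Again both arms must succeed.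
   - Fallback (sets out from 10, comes back at 27, the first transient of step 10, and hence at 31): the vinylketene is generated without any cyclobutenone.
   - Williamson alkylation of 10 with ethyl (E)-4-bromo-3-ethoxybut-2-enoate (K2CO3, DMF) gives the bis(4-aryloxy-3-ethoxybut-2-enoate) F6.
   - LiOH gives the diacid F7, and the alpha-chloroenamine of step 7 gives the bis(acid chloride) F8.
   - Et3N, added in the presence of 26, removes HCl by gamma-deprotonation. This is the classical vinylketene generation from alpha,beta-unsaturated acid chlorides, and it delivers 27 at or below room temperature.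
   - Capture by 26 gives 28, and heating completes the cascade to 31.

3. **Step 11.**
   - What may go wrong: cleavage may stay incomplete as partly dealkylated boron aryloxides precipitate. The free polyphenol may oxidise in air on work-up, and it may prove hard to separate from under-dealkylated material.
   - Fallback (sets out from 31, comes back at 32): purification is moved to a protected stage.
   - The crude product of the BBr3 treatment is not isolated but acetylated (Ac2O, pyridine) to the nonadecaacetate F9.
   - F9 is stable to air and silica and can be chromatographed or crystallised free of partly dealkylated congeners.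
   - Acid-catalysed methanolysis (HCl, degassed MeOH, argon) then releases 32.

**Further compounds**
F1 | step 10 | triisopropyl{[(2,4,6-trimethoxyphenyl)ethynyl]oxy}silane | COc1cc(OC)c(C#CO[Si](C(C)C)(C(C)C)C(C)C)c(OC)c1
F2 | step 10 | six-ring bis(resorcinol monosilyl ether), B1 and D4 as OTIPS, B5 and D6 free | COc1cc(Oc2c(OCC)cc(O[Si](C(C)C)(C(C)C)C(C)C)c(-c3c(OC)cc(OC)cc3OC)c2O)c(Oc2cc(OC)c(Cl)c(OC)c2)c(Oc2c(OCC)cc(O[Si](C(C)C)(C(C)C)C(C)C)c(-c3c(OC)cc(OC)cc3OC)c2O)c1
F3 | step 10 | bis(methyl ether) of F2 at B5 and D6 | COc1cc(Oc2c(OCC)cc(O[Si](C(C)C)(C(C)C)C(C)C)c(-c3c(OC)cc(OC)cc3OC)c2OC)c(Oc2cc(OC)c(Cl)c(OC)c2)c(Oc2c(OCC)cc(O[Si](C(C)C)(C(C)C)C(C)C)c(-c3c(OC)cc(OC)cc3OC)c2OC)c1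
F4 | step 10 | bisphenol with free B1 and D4 hydroxyls | COc1cc(Oc2c(OCC)cc(O)c(-c3c(OC)cc(OC)cc3OC)c2OC)c(Oc2cc(OC)c(Cl)c(OC)c2)c(Oc2c(OCC)cc(O)c(-c3c(OC)cc(OC)cc3OC)c2OC)c1
F5 | step 10 | fully alkylated eight-ring ether (B5 and D6 as methyl ethers) | COc1cc(Oc2c(OCC)cc(Oc3c(OC)cc(OC)cc3OC)c(-c3c(OC)cc(OC)cc3OC)c2OC)c(Oc2cc(OC)c(Cl)c(OC)c2)c(Oc2c(OCC)cc(Oc3c(OC)cc(OC)cc3OC)c(-c3c(OC)cc(OC)cc3OC)c2OC)c1
F6 | step 7 | diethyl (2E,2'E)-4,4'-{[2-(4-chloro-3,5-dimethoxyphenoxy)-5-methoxy-1,3-phenylene]bis(oxy)}bis(3-ethoxybut-2-enoate) | CCOC(=O)\C=C(OCC)/COc1cc(OC)cc(OC/C(OCC)=C\C(=O)OCC)c1Oc1cc(OC)c(Cl)c(OC)c1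
F7 | step 7 | the corresponding bis(3-ethoxybut-2-enoic acid) | OC(=O)\C=C(OCC)/COc1cc(OC)cc(OC/C(OCC)=C\C(O)=O)c1Oc1cc(OC)c(Cl)c(OC)c1
F8 | step 7 | the corresponding bis(3-ethoxybut-2-enoyl chloride) | ClC(=O)\C=C(OCC)/COc1cc(OC)cc(OC/C(OCC)=C\C(Cl)=O)c1Oc1cc(OC)c(Cl)c(OC)c1
F9 | step 11 | nonadecaacetate of 32 | CC(=O)Oc1cc(OC(C)=O)c(Oc2cc(OC(C)=O)c(Oc3cc(OC(C)=O)cc(Oc4c(OC(C)=O)cc(Oc5c(OC(C)=O)cc(OC(C)=O)cc5OC(C)=O)c(-c5c(OC(C)=O)cc(OC(C)=O)cc5OC(C)=O)c4OC(C)=O)c3Oc3cc(OC(C)=O)c(Cl)c(OC(C)=O)c3)c(OC(C)=O)c2-c2c(OC(C)=O)cc(OC(C)=O)cc2OC(C)=O)c(OC(C)=O)c1
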